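**Retrosynthetic overview**
1. Garcinisidone B comes from its bis-MOM ether; the seven-membered lactone (ring C) is closed last by carbodiimide lactonisation of a diaryl ether hydroxy acid.
2. The prenyl group and the phenol that closes the lactone both come from one aryl allyl ether on ring B: aromatic Claisen rearrangement after the coupling, then cross-metathesis with 2-methylbut-2-ene.
3. The diaryl ether comes from an Ullmann coupling of a 7-bromo-2,2-dimethylchromene-6-carboxylate (fragment A) with a 2-allyloxy-4-methoxy-5-(methoxymethoxy)phenol (fragment B).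
4. Fragment A: the key C–C bond is made by an intermolecular aldol-type condensation of 2-bromo-4,6-dihydroxybenzaldehyde with 3-methylbut-2-enal, followed by oxa-6π electrocyclisation.
5. Fragment B comes from vanillin (MOM, Baeyer–Villiger, ortho-formylation, allylation, Baeyer–Villiger). Ring order: pyran ring, then diaryl ether, then dioxepinone ring.

Assumption: the target has no stereocentre and no stereogenic double bond, so it is achiral and needs no enantiocontrol; the only transient stereocentres (in 6 and 22) are racemic and are destroyed.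

**Route**

Step 1
Reactants: 1 1-bromo-3,5-dimethoxybenzene
Product: 3 2-bromo-4,6-dimethoxybenzaldehyde, via aryl iminium chloride 2 (not isolated)
Conditions: POCl3, DMF, 0 to 90 °C; then aq. NaOAc
Reagents that add atoms: N,N-dimethylformamide CN(C)C=O; water O
Why: Vilsmeier–Haack formylation, in which the chloroiminium electrophile attacks the position ortho to one and para to the other methoxy group (next to bromine) rather than the crowded position between the two methoxy groups, and aqueous work-up hydrolyses iminium 2.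

Step 2
Reactants: 3 2-bromo-4,6-dimethoxybenzaldehyde
Product: 4 2-bromo-4,6-dihydroxybenzaldehyde
Conditions: BBr3 (4 equiv), CH2Cl2, −78 °C to rt; then H2O
Reagents that add atoms: none
Why: Lewis-acid ether cleavage, in which BBr3 complexes each methoxy oxygen and bromide removes the methyl group by SN2 while the aryl bromide and the aldehyde are untouched.

Step 3
Reactants: 4 2-bromo-4,6-dihydroxybenzaldehyde; 5 3-methylbut-2-enal
Product: 8 7-bromo-5-hydroxy-2,2-dimethyl-2H-chromene-6-carbaldehyde, via aldol adduct 6 (not isolated), via ortho-quinone methide 7 (not isolated)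
Conditions: Ca(OH)2 (1 equiv), MeOH, rt, 48 h
Reagents that add atoms: none
Why: Intermolecular aldol-type (Knoevenagel) condensation in which the calcium phenoxide of 4 attacks the aldehyde of 5 through the ring carbon between its two oxygens, dehydration of 6 gives ortho-quinone methide 7, and oxa-6π electrocyclisation through the non-chelated oxygen para to the formyl group closes the pyran ring; no stereocentre remains in 8.

Step 4
Reactants: 8 7-bromo-5-hydroxy-2,2-dimethyl-2H-chromene-6-carbaldehyde
Product: 9 7-bromo-5-(methoxymethoxy)-2,2-dimethyl-2H-chromene-6-carbaldehyde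
Conditions: MOMCl, K2CO3, acetone, reflux
Reagents that add atoms: chloromethyl methyl ether COCCl
Why: Williamson-type O-alkylation that caps the only (chelated) phenol as a base-stable MOM ether so that it cannot compete in the later Ullmann coupling.

Step 5
Reactants: 9 7-bromo-5-(methoxymethoxy)-2,2-dimethyl-2H-chromene-6-carbaldehyde
Product: 10 7-bromo-5-(methoxymethoxy)-2,2-dimethyl-2H-chromene-6-carboxylic acid
Conditions: NaClO2, NaH2PO4, 2-methylbut-2-ene (excess), t-BuOH/H2O, rt
Reagents that add atoms: sodium chlorite [Na+].[O-]Cl=O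
Why: Pinnick oxidation, in which buffered chlorous acid oxidises the hindered aldehyde and 2-methylbut-2-ene removes HOCl before it can attack the chromene or the arene.

Step 6
Reactants: 10 7-bromo-5-(methoxymethoxy)-2,2-dimethyl-2H-chromene-6-carboxylic acid
Product: 11 2-(trimethylsilyl)ethyl 7-bromo-5-(methoxymethoxy)-2,2-dimethyl-2H-chromene-6-carboxylate
Conditions: Me3SiCH2CH2OH, PPh3, DIAD, THF, 0 °C to rt
Reagents that add atoms: 2-(trimethylsilyl)ethanol C[Si](C)(C)CCO
Why: Mitsunobu esterification, in which the carboxylate is the nucleophile so the 2,6-disubstitution of the acid does not matter, and the silylethyl ester can later be removed by fluoride without acid or strong base.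

Step 7
Reactants: 12 vanillin (4-hydroxy-3-methoxybenzaldehyde)
Product: 13 3-methoxy-4-(methoxymethoxy)benzaldehyde
Conditions: MOMCl, i-Pr2NEt, CH2Cl2, 0 °C to rt
Reagents that add atoms: chloromethyl methyl ether COCCl
Why: Standard MOM protection of the vanillin phenol, which becomes the free ring B hydroxyl of the target and must stay masked until the last step.

Step 8
Reactants: 13 3-methoxy-4-(methoxymethoxy)benzaldehyde
Product: 15 3-methoxy-4-(methoxymethoxy)phenol, via aryl formate 14 (not isolated)
Conditions: mCPBA, CH2Cl2, 0 °C to rt; then K2CO3 (cat.), MeOH, rt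
Reagents that add atoms: mCPBA (3-chloroperoxybenzoic acid) OOC(=O)c1cccc(Cl)c1
Why: Baeyer–Villiger (Dakin-type) oxidation, in which the electron-rich aryl group migrates to give formate 14 and mild methanolysis frees the phenol.

Step 9
Reactants: 15 3-methoxy-4-(methoxymethoxy)phenol
Product: 17 2-hydroxy-4-methoxy-5-(methoxymethoxy)benzaldehyde, via hydroxymethylphenol 16 (not isolated)
Conditions: MgCl2, Et3N, (CH2O)n, MeCN, reflux; then cold 5% citric acid
Reagents that add atoms: paraformaldehyde (formaldehyde) C=O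
Why: Magnesium-mediated ortho-formylation (Casnati–Skattebøl), in which the magnesium phenoxide delivers formaldehyde to the less hindered ortho position (para to OMe, not the one flanked by OMe) and a second formaldehyde oxidises benzylic alkoxide 16 by hydride transfer.

Step 10
Reactants: 17 2-hydroxy-4-methoxy-5-(methoxymethoxy)benzaldehyde
Product: 18 4-methoxy-5-(methoxymethoxy)-2-(prop-2-en-1-yloxy)benzaldehyde
Conditions: allyl bromide, K2CO3, DMF, 50 °C
Reagents that add atoms: allyl bromide C=CCBr
Why: Williamson etherification that installs the allyl group, which first protects this oxygen and later supplies the carbon chain of the prenyl group.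

Step 11
Reactants: 18 4-methoxy-5-(methoxymethoxy)-2-(prop-2-en-1-yloxy)benzaldehyde
Product: 20 4-methoxy-5-(methoxymethoxy)-2-(prop-2-en-1-yloxy)phenol, via aryl formate 19 (not isolated)
Conditions: mCPBA (1.2 equiv), CH2Cl2, 0 °C; then K2CO3 (cat.), MeOH, rt
Reagents that add atoms: mCPBA (3-chloroperoxybenzoic acid) OOC(=O)c1cccc(Cl)c1
Why: Baeyer–Villiger oxidation and formate methanolysis, in which the trialkoxy-substituted aldehyde reacts with the peracid far faster than the terminal allyl ether olefin, giving a phenol whose only free hydroxyl is the future diaryl ether oxygen.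

Step 12
Reactants: 11 2-(trimethylsilyl)ethyl 7-bromo-5-(methoxymethoxy)-2,2-dimethyl-2H-chromene-6-carboxylate; 20 4-methoxy-5-(methoxymethoxy)-2-(prop-2-en-1-yloxy)phenol
Product: 21 2-(trimethylsilyl)ethyl 7-[4-methoxy-5-(methoxymethoxy)-2-(prop-2-en-1-yloxy)phenoxy]-5-(methoxymethoxy)-2,2-dimethyl-2H-chromene-6-carboxylate
Conditions: CuI (10 mol%), N,N-dimethylglycine·HCl (30 mol%), Cs2CO3, 1,4-dioxane, 100 °C, Ar
Reagents that add atoms: none
Why: Ligand-accelerated Ullmann diaryl ether synthesis with monovalent copper, helped by the ortho-ester on the bromide, and regiochemically unambiguous because 20 has a single free hydroxyl.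

Step 13
Reactants: 21 2-(trimethylsilyl)ethyl 7-[4-methoxy-5-(methoxymethoxy)-2-(prop-2-en-1-yloxy)phenoxy]-5-(methoxymethoxy)-2,2-dimethyl-2H-chromene-6-carboxylate
Product: 23 2-(trimethylsilyl)ethyl 7-[2-hydroxy-4-methoxy-5-(methoxymethoxy)-3-(prop-2-en-1-yl)phenoxy]-5-(methoxymethoxy)-2,2-dimethyl-2H-chromene-6-carboxylate, via ortho-dienone 22 (not isolated)
Conditions: PhNEt2, 185 °C, Ar
Reagents that add atoms: none
Why: Aromatic Claisen rearrangement, in which the [3,3] shift can only deliver the allyl group to the one free ortho position (between the oxygen and the methoxy group, the other ortho and the para position being substituted) and tautomerisation of dienone 22 frees exactly the phenol needed for lactonisation.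

Step 14
Reactants: 23 2-(trimethylsilyl)ethyl 7-[2-hydroxy-4-methoxy-5-(methoxymethoxy)-3-(prop-2-en-1-yl)phenoxy]-5-(methoxymethoxy)-2,2-dimethyl-2H-chromene-6-carboxylate
Product: 24 2-(trimethylsilyl)ethyl 7-[2-hydroxy-4-methoxy-5-(methoxymethoxy)-3-(3-methylbut-2-en-1-yl)phenoxy]-5-(methoxymethoxy)-2,2-dimethyl-2H-chromene-6-carboxylate
Conditions: 2-methylbut-2-ene (excess), second-generation Grubbs catalyst RuCl2(=CHPh)(PCy3)(H2IMes) (5 mol%), CH2Cl2, 40 °C
Reagents that add atoms: 2-methylbut-2-ene CC=C(C)C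
Why: Olefin cross-metathesis that converts the terminal allyl group into the prenyl group with loss of propene, while the ring-constrained chromene olefin next to a quaternary carbon is inert.

Step 15
Reactants: 24 2-(trimethylsilyl)ethyl 7-[2-hydroxy-4-methoxy-5-(methoxymethoxy)-3-(3-methylbut-2-en-1-yl)phenoxy]-5-(methoxymethoxy)-2,2-dimethyl-2H-chromene-6-carboxylate
Product: 25 7-[2-hydroxy-4-methoxy-5-(methoxymethoxy)-3-(3-methylbut-2-en-1-yl)phenoxy]-5-(methoxymethoxy)-2,2-dimethyl-2H-chromene-6-carboxylic acid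
Conditions: Bu4NF, THF, 0 °C to rt; then dilute HCl to pH 4
Reagents that add atoms: none
Why: Fluoride-induced β-elimination of the silylethyl ester, in which attack at silicon (not at the hindered carbonyl) releases the carboxylate, ethene and Me3SiF at room temperature without touching the MOM ethers, prenyl group or chromene.

Step 16
Reactants: 25 7-[2-hydroxy-4-methoxy-5-(methoxymethoxy)-3-(3-methylbut-2-en-1-yl)phenoxy]-5-(methoxymethoxy)-2,2-dimethyl-2H-chromene-6-carboxylic acid
Product: 27 garcinisidone B bis(methoxymethyl) ether, via O-acylisourea 26 (not isolated)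
Conditions: EDC·HCl, DMAP (cat.), CH2Cl2 (0.005 M), rt
Reagents that add atoms: none
Why: Steglich-type carbodiimide lactonisation, in which the only free phenol (ortho to the diaryl ether oxygen) attacks the activated acyl group and closes the seven-membered dioxepinone ring C at high dilution.

Step 17
Reactants: 27 garcinisidone B bis(methoxymethyl) ether
Product: 28 garcinisidone B
Conditions: 3 M aq. HCl, THF, 40 °C
Reagents that add atoms: none
Why: Acid-catalysed acetal hydrolysis that removes both MOM groups in an alcohol-free medium, so the hindered aryl lactone is not transesterified, the prenyl group has no free ortho hydroxyl to cyclise onto, and the acyl-deactivated chromene survives.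

**Compound list**
1 | 1-bromo-3,5-dimethoxybenzene | COc1cc(Br)cc(OC)c1 | starting material
2 | [(2-bromo-4,6-dimethoxyphenyl)methylidene]dimethyliminium chloride | C[N+](C)=Cc1c(Br)cc(OC)cc1OC.[Cl-] | intermediate (not isolated)
3 | 2-bromo-4,6-dimethoxybenzaldehyde | COc1cc(Br)c(C=O)c(OC)c1 | intermediate
4 | 2-bromo-4,6-dihydroxybenzaldehyde | O=Cc1c(Br)cc(O)cc1O | intermediate
5 | 3-methylbut-2-enal | CC(C)=CC=O | starting material
6 | 6-bromo-2,4-dihydroxy-3-(1-hydroxy-3-methylbut-2-en-1-yl)benzaldehyde (racemic aldol adduct) | O=Cc1c(Br)cc(O)c(C(O)C=C(C)C)c1O | intermediate (not isolated)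
7 | 6-bromo-2-hydroxy-3-(3-methylbut-2-en-1-ylidene)-4-oxocyclohexa-1,5-diene-1-carbaldehyde (ortho-quinone methide) | O=CC1=C(O)C(=CC=C(C)C)C(=O)C=C1Br | intermediate (not isolated)
8 | 7-bromo-5-hydroxy-2,2-dimethyl-2H-chromene-6-carbaldehyde | O=Cc1c(Br)cc2OC(C)(C)C=Cc2c1O | intermediate
9 | 7-bromo-5-(methoxymethoxy)-2,2-dimethyl-2H-chromene-6-carbaldehyde | O=Cc1c(Br)cc2OC(C)(C)C=Cc2c1OCOC | intermediate
10 | 7-bromo-5-(methoxymethoxy)-2,2-dimethyl-2H-chromene-6-carboxylic acid | OC(=O)c1c(Br)cc2OC(C)(C)C=Cc2c1OCOC | intermediate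
11 | 2-(trimethylsilyl)ethyl 7-bromo-5-(methoxymethoxy)-2,2-dimethyl-2H-chromene-6-carboxylate | C[Si](C)(C)CCOC(=O)c1c(Br)cc2OC(C)(C)C=Cc2c1OCOC | intermediate
12 | vanillin (4-hydroxy-3-methoxybenzaldehyde) | COc1cc(C=O)ccc1O | starting material
13 | 3-methoxy-4-(methoxymethoxy)benzaldehyde | COCOc1ccc(C=O)cc1OC | intermediate
14 | 3-methoxy-4-(methoxymethoxy)phenyl formate | COCOc1ccc(OC=O)cc1OC | intermediate (not isolated)
15 | 3-methoxy-4-(methoxymethoxy)phenol | COCOc1ccc(O)cc1OC | intermediate
16 | 2-(hydroxymethyl)-5-methoxy-4-(methoxymethoxy)phenol (present as its magnesium salt) | COCOc1cc(CO)c(O)cc1OC | intermediate (not isolated)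
17 | 2-hydroxy-4-methoxy-5-(methoxymethoxy)benzaldehyde | COCOc1cc(C=O)c(O)cc1OC | intermediate
18 | 4-methoxy-5-(methoxymethoxy)-2-(prop-2-en-1-yloxy)benzaldehyde | COCOc1cc(C=O)c(OCC=C)cc1OC | intermediate
19 | 4-methoxy-5-(methoxymethoxy)-2-(prop-2-en-1-yloxy)phenyl formate | COCOc1cc(OC=O)c(OCC=C)cc1OC | intermediate (not isolated)
20 | 4-methoxy-5-(methoxymethoxy)-2-(prop-2-en-1-yloxy)phenol | COCOc1cc(O)c(OCC=C)cc1OC | intermediate
21 | 2-(trimethylsilyl)ethyl 7-[4-methoxy-5-(methoxymethoxy)-2-(prop-2-en-1-yloxy)phenoxy]-5-(methoxymethoxy)-2,2-dimethyl-2H-chromene-6-carboxylate | C[Si](C)(C)CCOC(=O)c1c(Oc3cc(OCOC)c(OC)cc3OCC=C)cc2OC(C)(C)C=Cc2c1OCOC | intermediate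
22 | 2-(trimethylsilyl)ethyl 7-{[4-methoxy-3-(methoxymethoxy)-6-oxo-5-(prop-2-en-1-yl)cyclohexa-1,3-dien-1-yl]oxy}-5-(methoxymethoxy)-2,2-dimethyl-2H-chromene-6-carboxylate (racemic ortho-dienone) | C[Si](C)(C)CCOC(=O)c1c(OC3=CC(OCOC)=C(OC)C(CC=C)C3=O)cc2OC(C)(C)C=Cc2c1OCOC | intermediate (not isolated)
23 | 2-(trimethylsilyl)ethyl 7-[2-hydroxy-4-methoxy-5-(methoxymethoxy)-3-(prop-2-en-1-yl)phenoxy]-5-(methoxymethoxy)-2,2-dimethyl-2H-chromene-6-carboxylate | C[Si](C)(C)CCOC(=O)c1c(Oc3cc(OCOC)c(OC)c(CC=C)c3O)cc2OC(C)(C)C=Cc2c1OCOC | intermediate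
24 | 2-(trimethylsilyl)ethyl 7-[2-hydroxy-4-methoxy-5-(methoxymethoxy)-3-(3-methylbut-2-en-1-yl)phenoxy]-5-(methoxymethoxy)-2,2-dimethyl-2H-chromene-6-carboxylate | C[Si](C)(C)CCOC(=O)c1c(Oc3cc(OCOC)c(OC)c(CC=C(C)C)c3O)cc2OC(C)(C)C=Cc2c1OCOC | intermediate
25 | 7-[2-hydroxy-4-methoxy-5-(methoxymethoxy)-3-(3-methylbut-2-en-1-yl)phenoxy]-5-(methoxymethoxy)-2,2-dimethyl-2H-chromene-6-carboxylic acid | OC(=O)c1c(Oc3cc(OCOC)c(OC)c(CC=C(C)C)c3O)cc2OC(C)(C)C=Cc2c1OCOC | intermediate
26 | O-acylisourea of 25 formed with EDC | CCN=C(NCCCN(C)C)OC(=O)c1c(Oc3cc(OCOC)c(OC)c(CC=C(C)C)c3O)cc2OC(C)(C)C=Cc2c1OCOC | intermediate (not isolated)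
27 | garcinisidone B bis(methoxymethyl) ether (depsidone with both phenols as MOM ethers) | COc1c(OCOC)cc2c(c1CC=C(C)C)OC(=O)c1c(cc3c(c1OCOC)C=CC(C)(C)O3)O2 | intermediate
28 | garcinisidone B (achiral depsidone: ring A carries the chelated OH and the fused 2,2-dimethylpyran; ring B carries prenyl next to the ester oxygen, then OMe, then OH) | COc1c(O)cc2c(c1CC=C(C)C)OC(=O)c1c(cc3c(c1O)C=CC(C)(C)O3)O2 | target

**Totals and risks**

Total step count: 17. Longest linear sequence: 12 steps (steps 1–6, then 12–17, from 1 to 28); the fragment B branch is 5 steps (7–11) before the coupling.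

The three steps most likely to fail:

Step 12 (Ullmann coupling). Both partners are electron-rich and ortho-substituted, so the coupling may stall or give hydrodebromination. In that case the ether bond is made at the aldehyde oxidation level, where the ortho-formyl group makes the bromide much more reactive. The fallback sets out from 9 (together with 20) and comes back to the route at 21. Compounds 9 and 20 are condensed (K2CO3, CuO, pyridine, 115 °C) to 7-[4-methoxy-5-(methoxymethoxy)-2-(prop-2-en-1-yloxy)phenoxy]-5-(methoxymethoxy)-2,2-dimethyl-2H-chromene-6-carbaldehyde F1. Pinnick oxidation (NaClO2, NaH2PO4, 2-methylbut-2-ene) then gives 7-[4-methoxy-5-(methoxymethoxy)-2-(prop-2-en-1-yloxy)phenoxy]-5-(methoxymethoxy)-2,2-dimethyl-2H-chromene-6-carboxylic acid F2. Mitsunobu esterification with 2-(trimethylsilyl)ethanol (PPh3, DIAD) returns 21.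

Step 13 (Claisen rearrangement at 185 °C on the advanced intermediate). Thermal damage to the MOM ethers or the ester, or partial premature ring closure, could lower the yield. In that case the [3,3] shift is moved to the small, robust aldehyde and an allyl ether is then used purely as a protecting group. The fallback sets out from 18 and comes back to the route at 23.
- Heating 18 (PhNEt2, 190 °C) gives, through 4-methoxy-3-(methoxymethoxy)-6-oxo-5-(prop-2-en-1-yl)cyclohexa-1,3-diene-1-carbaldehyde F3 (not isolated), 2-hydroxy-4-methoxy-5-(methoxymethoxy)-3-(prop-2-en-1-yl)benzaldehyde F4.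
- Re-allylation (allyl bromide, K2CO3, DMF) gives 4-methoxy-5-(methoxymethoxy)-3-(prop-2-en-1-yl)-2-(prop-2-en-1-yloxy)benzaldehyde F5.
- mCPBA, then K2CO3/MeOH, gives, through 4-methoxy-5-(methoxymethoxy)-3-(prop-2-en-1-yl)-2-(prop-2-en-1-yloxy)phenyl formate F6 (not isolated), 4-methoxy-5-(methoxymethoxy)-3-(prop-2-en-1-yl)-2-(prop-2-en-1-yloxy)phenol F7.
- Ullmann coupling with 11 under the step 12 conditions gives 2-(trimethylsilyl)ethyl 7-[4-methoxy-5-(methoxymethoxy)-3-(prop-2-en-1-yl)-2-(prop-2-en-1-yloxy)phenoxy]-5-(methoxymethoxy)-2,2-dimethyl-2H-chromene-6-carboxylate F8.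
- O-deallylation with zerovalent palladium (Pd(PPh3)4, morpholine, THF, rt), which leaves the C-allyl group alone, returns 23.

Step 17 (final acid deprotection). The aryl lactone, the prenyl group and the chromene are all exposed to aqueous acid. If the lactone suffers, the order of the last two operations is reversed so that ring closure is the final step. The fallback sets out from 25 and comes back to the route at 28. Both MOM groups are removed from 25 (HCl, MeOH/THF, rt, argon) to give 7-[2,5-dihydroxy-4-methoxy-3-(3-methylbut-2-en-1-yl)phenoxy]-5-hydroxy-2,2-dimethyl-2H-chromene-6-carboxylic acid F9. This is an air-sensitive hydroquinone and is used at once. It is lactonised at high dilution (DCC, THF, rt, argon); only the phenol ortho to the diaryl ether oxygen can form the seven-membered ring, so 28 is obtained directly.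

**Further compounds**
F1 | step 12 | 7-[4-methoxy-5-(methoxymethoxy)-2-(prop-2-en-1-yloxy)phenoxy]-5-(methoxymethoxy)-2,2-dimethyl-2H-chromene-6-carbaldehyde | O=Cc1c(Oc3cc(OCOC)c(OC)cc3OCC=C)cc2OC(C)(C)C=Cc2c1OCOC
F2 | step 12 | 7-[4-methoxy-5-(methoxymethoxy)-2-(prop-2-en-1-yloxy)phenoxy]-5-(methoxymethoxy)-2,2-dimethyl-2H-chromene-6-carboxylic acid | OC(=O)c1c(Oc3cc(OCOC)c(OC)cc3OCC=C)cc2OC(C)(C)C=Cc2c1OCOC
F3 | step 13 | 4-methoxy-3-(methoxymethoxy)-6-oxo-5-(prop-2-en-1-yl)cyclohexa-1,3-diene-1-carbaldehyde (racemic, not isolated) | COCOC1=C(OC)C(CC=C)C(=O)C(C=O)=C1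
F4 | step 13 | 2-hydroxy-4-methoxy-5-(methoxymethoxy)-3-(prop-2-en-1-yl)benzaldehyde | COCOc1cc(C=O)c(O)c(CC=C)c1OC
F5 | step 13 | 4-methoxy-5-(methoxymethoxy)-3-(prop-2-en-1-yl)-2-(prop-2-en-1-yloxy)benzaldehyde | COCOc1cc(C=O)c(OCC=C)c(CC=C)c1OC
F6 | step 13 | 4-methoxy-5-(methoxymethoxy)-3-(prop-2-en-1-yl)-2-(prop-2-en-1-yloxy)phenyl formate (not isolated) | COCOc1cc(OC=O)c(OCC=C)c(CC=C)c1OC
F7 | step 13 | 4-methoxy-5-(methoxymethoxy)-3-(prop-2-en-1-yl)-2-(prop-2-en-1-yloxy)phenol | COCOc1cc(O)c(OCC=C)c(CC=C)c1OC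
F8 | step 13 | 2-(trimethylsilyl)ethyl 7-[4-methoxy-5-(methoxymethoxy)-3-(prop-2-en-1-yl)-2-(prop-2-en-1-yloxy)phenoxy]-5-(methoxymethoxy)-2,2-dimethyl-2H-chromene-6-carboxylate | C[Si](C)(C)CCOC(=O)c1c(Oc3cc(OCOC)c(OC)c(CC=C)c3OCC=C)cc2OC(C)(C)C=Cc2c1OCOC
F9 | step 17 | 7-[2,5-dihydroxy-4-methoxy-3-(3-methylbut-2-en-1-yl)phenoxy]-5-hydroxy-2,2-dimethyl-2H-chromene-6-carboxylic acid | OC(=O)c1c(Oc3cc(O)c(OC)c(CC=C(C)C)c3O)cc2OC(C)(C)C=Cc2c1O
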